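**Retrosynthetic overview**
- 10 ⇒ 5: cut the O1–C2 bond of ring C. O1 is traced back to the 6'-methoxy oxygen of chalcone 5 (its methyl is lost). The 2'-OH of 5 survives as the 5-OH, so no protecting group and no final deprotection are needed.
- 5 ⇒ 3 + 4: the Cα=Cβ bond comes from a Claisen–Schmidt condensation.
- 3 ⇒ 1: C-acetylation of 3,4,5-trimethoxyphenol.
- Rings A and B are bought. Ring C is the only ring made, and it is closed last.

Assumption: altisin has no stereocentre, and ring B is symmetric about the C2–C1' bond. The target is therefore achiral and no enantiomer question arises. The only stereo-element on the way is the E alkene of 5.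

**Step 1**
Reactants: 1 3,4,5-trimethoxyphenol
Product: 3 1-(6-hydroxy-2,3,4-trimethoxyphenyl)ethan-1-one, via acetophenone difluoroboron chelate 2 (not isolated)
Conditions: AcOH (3 equiv), BF3·OEt2 (neat), 85 °C, 2.5 h; then H2O
Reagents that add atoms: acetic acid CC(=O)O
Why: Friedel–Crafts (Nencki-type) C-acylation of a very electron-rich phenol whose two free ring positions are equivalent, with the product held in the flask as chelate 2, which stops a second acylation and spares the methyl ethers until water releases 3.

**Step 2**
Reactants: 3 1-(6-hydroxy-2,3,4-trimethoxyphenyl)ethan-1-one; 4 2,6-dimethoxybenzaldehyde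
Product: 5 (E)-3-(2,6-dimethoxyphenyl)-1-(6-hydroxy-2,3,4-trimethoxyphenyl)prop-2-en-1-one
Conditions: KOH (50% aq, 10 equiv), EtOH, rt, 48 h; then 1 M HCl
Reagents that add atoms: none
Why: Claisen–Schmidt aldol condensation in which the methyl ketone enolate of 3 adds to the non-enolisable aldehyde 4 and E1cB loss of water gives the conjugated E alkene, while the 2'-phenolate keeps the chalcone from closing to a flavanone in base.

**Step 3**
Reactants: 5 (E)-3-(2,6-dimethoxyphenyl)-1-(6-hydroxy-2,3,4-trimethoxyphenyl)prop-2-en-1-one
Product: 10 altisin, via chalcone difluoroboron chelate 6 (not isolated), via ring-closed borate enolate 7 (not isolated), via 3-iodoflavanone chelate 8 (not isolated), via flavone difluoroboron chelate 9 (not isolated)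
Conditions: BF3·OEt2 (1.3 equiv), CH2Cl2, rt, 1 h, evaporate (toluene chase); Bu4NI (1.5 equiv), dry K2CO3 (4 equiv), I2 (1.05 equiv, fed over 4 h), MeCN, 80 °C, closed vessel; N2 purge; then MeOH/H2O 4:1, 60 °C
Reagents that add atoms: none
Why: Proposed new method: boron-gated demethylative oxidative ring closure, in which BF3 turns the 2'-OH/C=O pair of 5 into the six-membered O–BF2–O chelate 6, which masks the only free phenol, holds the carbonyl oxygen on the 2' side so that the enone arm lies against the 6'-OMe, and makes Cβ strongly electrophilic, so that the 6'-methoxy oxygen adds 6-endo to Cβ and iodide takes the methyl off the resulting aryl methyl oxonium (or off the activated ether just before closure) as MeI to give enolate 7, I2 iodinates C3 and returns the iodide, K2CO3 removes HI to aromatise ring C (the racemic centres of 7 and 8 are erased) and water frees the 5-OH; I2 is fed slowly so that free iodide always outweighs triiodide, a wrongly cleaved 4'- or ring B ether is re-methylated by the retained MeI while only the 6'-phenolate is drained irreversibly, and the closest known reaction types are the ICl-induced demethylative cyclisation of 2-methoxyaryl ynones to chromones, the I2-mediated oxidative cyclisation of 2'-hydroxychalcones and chelation-directed ether cleavage by boron halides, none of which closes a chalcone through a methoxy oxygen beside a masked phenol.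

**Compound list**
1 | 3,4,5-trimethoxyphenol | COc1cc(O)cc(OC)c1OC | starting material
2 | difluoroboron chelate of 3 (boron bound to the phenolate and ketone oxygens), formed in the flask | CC1=[O+][B-](F)(F)Oc2cc(OC)c(OC)c(OC)c21 | intermediate
3 | 1-(6-hydroxy-2,3,4-trimethoxyphenyl)ethan-1-one | CC(=O)c1c(O)cc(OC)c(OC)c1OC | intermediate
4 | 2,6-dimethoxybenzaldehyde | COc1cccc(OC)c1C=O | starting material
5 | (E)-3-(2,6-dimethoxyphenyl)-1-(6-hydroxy-2,3,4-trimethoxyphenyl)prop-2-en-1-one | COc1cccc(OC)c1/C=C/C(=O)c1c(O)cc(OC)c(OC)c1OC | intermediate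
6 | difluoroboron chelate of 5 (E alkene kept), formed in the flask | COc1cccc(OC)c1/C=C/C1=[O+][B-](F)(F)Oc2cc(OC)c(OC)c(OC)c21 | intermediate
7 | tetrabutylammonium salt of the ring-closed difluoroborate enolate (flav-3-ene, boron bridging O4 and O5; racemic at C2), formed in the flask | CCCC[N+](CCCC)(CCCC)CCCC.COc1cccc(OC)c1C1C=C2O[B-](F)(F)Oc3cc(OC)c(OC)c(O1)c23 | intermediate
8 | difluoroboron chelate of 3-iodo-5-hydroxy-7,8-dimethoxy-2-(2,6-dimethoxyphenyl)chroman-4-one (racemic), formed in the flask | COc1cccc(OC)c1C1Oc2c(OC)c(OC)cc3O[B-](F)(F)[O+]=C(C1I)c23 | intermediate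
9 | difluoroboron chelate of altisin (boron bridging O4 and O5), formed in the flask | COc1cccc(OC)c1C1=CC2=[O+][B-](F)(F)Oc3cc(OC)c(OC)c(O1)c23 | intermediate
10 | altisin, 5-hydroxy-7,8-dimethoxy-2-(2,6-dimethoxyphenyl)-4H-chromen-4-one | COc1cccc(OC)c1-c1cc(=O)c2c(O)cc(OC)c(OC)c2o1 | target

**Total step count:** 3. Ketone 3 is also a catalogue compound, and buying it leaves 2 steps.
**Longest linear sequence:** 3.

**Steps most likely to fail**

1. **Step 3 (new step).**
   - Risks:
     - Iodide may attack the 4'-ether or a ring B ether faster than ring closure drains the 6'-position.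
     - The chelate may be lost early. Closure would then run through the free phenol and give the 5,6,7-trimethoxy isomer, which is recognisable because it lacks the chelated OH signal.
     - Surplus I2 may iodinate C6.
   - Fallback (known chemistry only): it sets out from 4 and comes back at 10.
     - Compound 4 is condensed (KOH, EtOH) with bought 1-(2-hydroxy-3,4,6-trimethoxyphenyl)ethan-1-one F1. This gives (E)-3-(2,6-dimethoxyphenyl)-1-(2-hydroxy-3,4,6-trimethoxyphenyl)prop-2-en-1-one F2.
     - Catalytic I2 in DMSO at 130 °C closes ring C through the free phenol. This gives 5,7,8-trimethoxy-2-(2,6-dimethoxyphenyl)-4H-chromen-4-one F3.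
     - BCl3 in CH2Cl2 at −78 to 0 °C cleaves only the 5-O-methyl group, which lies peri to the carbonyl. This gives 10.

2. **Step 2.**
   - Risks: aldehyde 4 is hindered and electron-rich, so the condensation may stall or give partly cyclised material.
   - Fallback: it sets out from 4, with 1 as partner, and comes back at 5.
     - A Doebner–Knoevenagel reaction of 4 with malonic acid (pyridine, catalytic piperidine, 100 °C) runs through 2-(2,6-dimethoxybenzylidene)malonic acid F4. It gives (E)-3-(2,6-dimethoxyphenyl)acrylic acid F5.
     - F5 C-acylates phenol 1 directly in BF3·OEt2 at 80 °C. Water work-up delivers 5 without passing through 3.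

3. **Step 1.**
   - Risks: the reaction may stop at the O-acetate, or the ether next to the new ketone may be partly lost on overheating.
   - Fallback: it sets out from 1 and comes back at 3.
     - A Houben–Hoesch reaction of 1 with MeCN (ZnCl2, HCl gas, Et2O, 0 °C) precipitates 1-(6-hydroxy-2,3,4-trimethoxyphenyl)ethan-1-iminium chloride F6.
     - Boiling F6 in water gives 3.

**Further compounds**
F1 | step 3 | 1-(2-hydroxy-3,4,6-trimethoxyphenyl)ethan-1-one (bought) | CC(=O)c1c(O)c(OC)c(OC)cc1OC
F2 | step 3 | (E)-3-(2,6-dimethoxyphenyl)-1-(2-hydroxy-3,4,6-trimethoxyphenyl)prop-2-en-1-one | COc1cccc(OC)c1/C=C/C(=O)c1c(O)c(OC)c(OC)cc1OC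
F3 | step 3 | 5,7,8-trimethoxy-2-(2,6-dimethoxyphenyl)-4H-chromen-4-one | COc1cccc(OC)c1-c1cc(=O)c2c(OC)cc(OC)c(OC)c2o1
F4 | step 2 | 2-(2,6-dimethoxybenzylidene)malonic acid | COc1cccc(OC)c1C=C(C(=O)O)C(=O)O
F5 | step 2 | (E)-3-(2,6-dimethoxyphenyl)acrylic acid | COc1cccc(OC)c1/C=C/C(=O)O
F6 | step 1 | 1-(6-hydroxy-2,3,4-trimethoxyphenyl)ethan-1-iminium chloride | CC(=[NH2+])c1c(O)cc(OC)c(OC)c1OC.[Cl-]
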